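**Retrosynthetic overview**

1. Feature: in the ten-membered ring C1–C10, the oxygen-bearing C6 lies between the E-trisubstituted C4=C5 unit (later the C4–C5 oxirane) and C7, which carries the C11(=C13)–C12 acrylate. C6 is therefore made by adding a C5 alkenyl metal to a C6 aldehyde, and the new hydroxyl then closes the γ-lactone (O–C6–C7–C11–C12).
2. The seco iodoalkene aldehyde 32 is cut at C9–C10. Dienoate 5 (C1–C5, C10, C14, C15; from pent-4-yn-1-ol) acts as an acrylate α-anion equivalent (amide conjugate addition/aldol, then Cope elimination) toward aldehyde 20 (C6–C9, C11–C13).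
3. Aldehyde 20 comes from an Evans syn-aldol of a succinate imide (C7, C8) followed by α-methylenation; C9 is set by Felkin–Anh addition.
4. After ring closure: lactonisation, C8 desilylation, esterification with chlorohydrin acid 25 (from angelic acid by Katsuki–Sharpless epoxidation and HCl opening), and C4=C5 epoxidation.
5. Ring order: ten-membered carbocycle (step 20), γ-lactone (step 21), oxirane (step 24).

Key step: step 20

Remark (assumption): atoms carry germacranolide numbers (ring C1–C10; C11–C13 on C7; C14 the ester carbon on C10; C15 the methyl on C4; acid carbons primed). The C12 ester, which is lost on lactonisation, is carried as the tert-butyl ester so that no γ-lactone can form before the ring closure. Compounds 6, 7 and 10 are taken as commercial.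

**Dienoate 5**

Step 1
Reactants: 1 pent-4-yn-1-ol
Product: 3 (E)-5-iodo-4-methylpent-4-en-1-ol, via alkenylalane 2 (not isolated)
Conditions: AlMe3 (3 equiv), Cp2ZrCl2 (0.25 equiv), CH2Cl2, 0 °C → rt; then I2, THF, −30 → 0 °C; dilute aq. HCl
Reagents that add atoms: trimethylaluminium C[Al](C)C; iodine II
Why: Zirconium-catalysed carboalumination (Negishi) adds Me–Al syn across the terminal alkyne with methyl on the internal carbon, and iodinolysis of the alkenyl–Al bond with retention should give the E iodoalkene.

Step 2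
Reactants: 3 (E)-5-iodo-4-methylpent-4-en-1-ol
Product: 5 methyl (2E,6E)-7-iodo-6-methylhepta-2,6-dienoate, via aldehyde 4 (not isolated)
Conditions: PhI(OAc)2, TEMPO (10 mol%), CH2Cl2, rt; then Ph3P=CHCO2Me, rt
Reagents that add atoms: methyl (triphenylphosphoranylidene)acetate COC(=O)C=P(c1ccccc1)(c1ccccc1)c1ccccc1
Why: Oxoammonium oxidation stops at the aldehyde, which is trapped in the same flask by the stabilised ylide in an E-selective Wittig olefination; the alkenyl iodide is inert to both.

**Aldehyde 20**

Step 3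
Reactants: 6 4-tert-butoxy-4-oxobutanoic acid; 7 (R)-4-benzyloxazolidin-2-one
Product: 9 tert-butyl 4-[(R)-4-benzyl-2-oxooxazolidin-3-yl]-4-oxobutanoate, via mixed pivalic anhydride 8 (not isolated)
Conditions: PivCl, Et3N, THF, −20 °C; then LiCl, 7, −20 °C → rt
Reagents that add atoms: none
Why: Mixed-anhydride N-acylation of the oxazolidinone, in which the nucleophile attacks the unhindered succinyl carbonyl and not the pivaloyl carbonyl.

Step 4
Reactants: 9 tert-butyl 4-[(R)-4-benzyl-2-oxooxazolidin-3-yl]-4-oxobutanoate; 10 2-[(4-methoxybenzyl)oxy]acetaldehyde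
Product: 12 tert-butyl (3R,4R)-3-[(R)-4-benzyl-2-oxooxazolidine-3-carbonyl]-4-hydroxy-5-[(4-methoxybenzyl)oxy]pentanoate, via Z boron enolate 11 (not isolated)
Conditions: Bu2BOTf, iPr2NEt, CH2Cl2, −78 → 0 °C; 10, −78 → 0 °C; pH 7 buffer, MeOH, 30% H2O2, 0 °C
Reagents that add atoms: none
Why: Evans syn-aldol reaction, in which only the imide is enolised to the Z boron enolate and the Zimmerman–Traxler chair with the aldehyde on the face away from the benzyl group of the R auxiliary should set C7 and C8 syn in the absolute sense shown (3R,4R in this compound).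

Step 5
Reactants: 12 syn-aldol adduct
Product: 13 tert-butyl (3R,4R)-3-[(R)-4-benzyl-2-oxooxazolidine-3-carbonyl]-4-[(tert-butyldimethylsilyl)oxy]-5-[(4-methoxybenzyl)oxy]pentanoate
Conditions: TBSOTf, 2,6-lutidine, CH2Cl2, −78 → 0 °C
Reagents that add atoms: tert-butyldimethylsilyl triflate CC(C)(C)[Si](C)(C)OS(=O)(=O)C(F)(F)F
Why: Silyl triflate silylation of the secondary aldol hydroxyl, done at once so that it can neither lactonise onto the ester nor undergo retro-aldol cleavage.

Step 6
Reactants: 13 silylated aldol adduct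
Product: 14 tert-butyl (3S,4R)-4-[(tert-butyldimethylsilyl)oxy]-3-(hydroxymethyl)-5-[(4-methoxybenzyl)oxy]pentanoate
Conditions: LiBH4, MeOH (1.1 equiv), THF, 0 °C; aq. NH4Cl
Reagents that add atoms: none
Why: Reductive removal of the auxiliary, in which borohydride attacks the activated exocyclic imide carbonyl while the tert-butyl ester is inert and cannot lactonise, and C7 is not epimerised (its descriptor changes only through priorities).

Step 7
Reactants: 14 primary alcohol
Product: 15 tert-butyl (3S,4R)-4-[(tert-butyldimethylsilyl)oxy]-5-[(4-methoxybenzyl)oxy]-3-{[(triethylsilyl)oxy]methyl}pentanoate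
Conditions: TESCl, imidazole, CH2Cl2, 0 °C
Reagents that add atoms: chlorotriethylsilane CC[Si](Cl)(CC)CC
Why: Standard silylation of the primary alcohol, giving a triethylsilyl ether that can later be removed in the presence of the secondary TBS ether.

Step 8
Reactants: 15 bis-silyl ether ester
Product: 18 tert-butyl (3S,4R)-4-[(tert-butyldimethylsilyl)oxy]-5-[(4-methoxybenzyl)oxy]-2-methylidene-3-{[(triethylsilyl)oxy]methyl}pentanoate, via Mannich base 16 (not isolated), via ammonium iodide 17 (not isolated)
Conditions: LiN(iPr)2 (from iPr2NH, nBuLi), THF, −78 °C; Me2N=CH2 iodide, −78 °C → rt; then MeI, MeOH, rt; then DBU, CH2Cl2, rt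
Reagents that add atoms: dimethylmethyleneiminium iodide (Eschenmoser's salt) C=[N+](C)C.[I-]
Why: Classical α-methylenation of an ester by enolate Mannich reaction, quaternisation and base-induced elimination of trimethylamine; the C11 centre formed in between is lost again, and C7 carries no leaving group and is not acidic enough to be touched.

Step 9
Reactants: 18 acrylate with PMB ether
Product: 19 tert-butyl (3S,4R)-4-[(tert-butyldimethylsilyl)oxy]-5-hydroxy-2-methylidene-3-{[(triethylsilyl)oxy]methyl}pentanoate
Conditions: DDQ, CH2Cl2/pH 7 buffer (10:1), 0 °C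
Reagents that add atoms: none
Why: Oxidative cleavage of the p-methoxybenzyl ether (hydride abstraction by DDQ, then hydrolysis) under buffered conditions, which leaves both silyl ethers and the acrylate untouched.

Step 10
Reactants: 19 primary C9 alcohol
Product: 20 tert-butyl (3S,4R)-4-[(tert-butyldimethylsilyl)oxy]-2-methylidene-5-oxo-3-{[(triethylsilyl)oxy]methyl}pentanoate
Conditions: Dess–Martin periodinane, pyridine, CH2Cl2, 0 °C → rt; used directly
Reagents that add atoms: none
Why: Dess–Martin oxidation under buffered, non-basic conditions should give the α-silyloxy aldehyde without epimerisation at C8.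

**Side-chain acid 25**

Step 11
Reactants: 21 angelic acid
Product: 22 (Z)-2-methylbut-2-en-1-ol
Conditions: LiAlH4, Et2O, 0 °C → rt; H2O, aq. NaOH
Reagents that add atoms: none
Why: Hydride reduction of the acid to the allylic alcohol; LiAlH4 neither reduces nor isomerises the unactivated trisubstituted Z alkene.

Step 12
Reactants: 22 (Z)-2-methylbut-2-en-1-ol
Product: 23 [(2S,3R)-2,3-dimethyloxiran-2-yl]methanol
Conditions: Ti(OiPr)4 (10 mol%), L-(+)-diethyl tartrate (12 mol%), tBuOOH, 4 Å molecular sieves, CH2Cl2, −20 °C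
Reagents that add atoms: tert-butyl hydroperoxide CC(C)(C)OO
Why: Katsuki–Sharpless asymmetric epoxidation, in which the titanium–L-(+)-tartrate catalyst delivers oxygen to the alkene face that gives 2S epoxy alcohols, here (2S,3R) because the alkene is Z.

Step 13
Reactants: 23 epoxy alcohol
Product: 24 (2R,3R)-2,3-dimethyloxirane-2-carboxylic acid
Conditions: RuCl3 hydrate (2 mol%), NaIO4 (4 equiv), MeCN/EtOAc/H2O, 0 °C → rt
Reagents that add atoms: sodium periodate [Na+].[O-]I(=O)(=O)=O; water O
Why: Ruthenium tetroxide oxidation (catalytic RuCl3, NaIO4) takes the primary alcohol to the acid without opening the epoxide; both stereocentres are untouched and C2 becomes R only through a priority change.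

Step 14
Reactants: 24 epoxy acid
Product: 25 (2S,3S)-3-chloro-2-hydroxy-2-methylbutanoic acid
Conditions: HCl (2 M in Et2O), CH2Cl2, −20 → 0 °C
Reagents that add atoms: hydrogen chloride Cl
Why: Acid-promoted epoxide opening in which chloride attacks C3, the carbon remote from the electron-withdrawing carboxyl group, by SN2 displacement with inversion, while C2 keeps its oxygen and configuration.

**Union, ring closure and endgame**

Step 15
Reactants: 5 methyl (2E,6E)-7-iodo-6-methylhepta-2,6-dienoate; 20 α-silyloxy aldehyde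
Product: 27 β-dibenzylamino aldol adduct (9S,8R,7S; C1 and C10 as the anti pair), via lithium β-amino enolate 26 (not isolated)
Conditions: Bn2NH, nBuLi, THF, −78 °C; 5, −78 °C; then 20, −78 °C; AcOH quench at −78 °C
Reagents that add atoms: dibenzylamine C(NCc1ccccc1)c1ccccc1
Why: Tandem aza-Michael–aldol reaction, in which LiNBn2 adds 1,4 to the enoate and the resulting β-amino ester enolate (an acrylate α-anion equivalent) adds to the α-silyloxy aldehyde under Felkin–Anh control (OTBS anti to the nucleophile) to set 9S, anti to O8, while C1 and C10 should form mainly anti to each other and are removed in the next step.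

Step 16
Reactants: 27 β-dibenzylamino aldol adduct
Product: 29 tert-butyl (3S,4R,5S,6E,10E)-4-[(tert-butyldimethylsilyl)oxy]-5-hydroxy-11-iodo-6-(methoxycarbonyl)-10-methyl-2-methylidene-3-{[(triethylsilyl)oxy]methyl}undeca-6,10-dienoate, via amine N-oxide 28 (not isolated)
Conditions: mCPBA (1.05 equiv), CH2Cl2, −20 °C → rt
Reagents that add atoms: none
Why: Amine N-oxidation followed by Cope elimination, whose syn course across C1–C10 from the anti adduct should give the E enoate with C2 cis to C9, while the electron-poor and iodine-deactivated alkenes are not epoxidised at this temperature.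

Step 17
Reactants: 29 allylic C9 alcohol
Product: 30 tert-butyl (3S,4R,5S,6E,10E)-5-acetoxy-4-[(tert-butyldimethylsilyl)oxy]-11-iodo-6-(methoxycarbonyl)-10-methyl-2-methylidene-3-{[(triethylsilyl)oxy]methyl}undeca-6,10-dienoate
Conditions: Ac2O, pyridine, DMAP (cat.), CH2Cl2, 0 °C → rt
Reagents that add atoms: acetic anhydride CC(=O)OC(C)=O
Why: DMAP-catalysed acylation of the hindered secondary allylic alcohol.

Step 18
Reactants: 30 acetate with C6 triethylsilyl ether
Product: 31 tert-butyl (3S,4R,5S,6E,10E)-5-acetoxy-4-[(tert-butyldimethylsilyl)oxy]-3-(hydroxymethyl)-11-iodo-6-(methoxycarbonyl)-10-methyl-2-methylideneundeca-6,10-dienoate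
Conditions: HF·pyridine, pyridine, THF, 0 °C
Reagents that add atoms: none
Why: Buffered HF·pyridine cleaves the primary triethylsilyl ether much faster than the hindered secondary TBS ether, the acetate and esters are stable, and the tert-butyl ester cannot lactonise with the freed C6 hydroxyl.

Step 19
Reactants: 31 primary C6 alcohol
Product: 32 seco iodoalkene aldehyde, tert-butyl (3R,4R,5S,6E,10E)-5-acetoxy-4-[(tert-butyldimethylsilyl)oxy]-3-formyl-11-iodo-6-(methoxycarbonyl)-10-methyl-2-methylideneundeca-6,10-dienoate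
Conditions: Dess–Martin periodinane, pyridine, CH2Cl2, 0 °C; filtered and used at once
Reagents that add atoms: none
Why: Dess–Martin oxidation under neutral conditions; because C7–H is α to the formyl group and allylic, the aldehyde is not chromatographed, to avoid epimerisation, alkene migration or loss of the β-silyloxy group.

Step 20
Reactants: 32 seco iodoalkene aldehyde
Product: 33 ten-membered C6 allylic alcohol (C6–OH with H6 anti to H7; tert-butyl acrylate on C7; TBS ether at C8; acetate at C9; methyl ester on C10; E-C4=C5; C1=C10 with C2 cis to C9)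
Conditions: CrCl2 (10 equiv), NiCl2 (1 mol% of the CrCl2), degassed DMSO, rt, 32 added slowly to 0.002 M; aq. NH4Cl
Reagents that add atoms: none
Why: Divalent chromium reduces NiCl2 to zerovalent nickel, which inserts into the alkenyl C5–I bond; the alkenyl group is passed to trivalent chromium and the alkenylchromium adds to the C6 aldehyde, the Nozaki–Hiyama–Kishi reaction in its macrocyclising form. The ten-membered carbocycle closes by 10-exo-trig attack of C5 on the formyl carbon at high dilution, with the E geometry of C4=C5 retained inside the ring. The new C6 stereocentre is set by the substrate: Felkin–Anh approach anti to the C7–C8 bond, with the planar acrylate in the medium position, should place O6 syn to C11 and H6 anti to H7, as the target requires. The step needs insertion into the only C–I bond and addition to the aldehyde in preference to the three esters, which the low basicity and carbonyl selectivity of alkenylchromium reagents secure. It also needs ring closure to win over oligomerisation, which slow addition and the two folding elements of the chain (the C1=C10 enoate with C2 cis to C9, and the E alkenyl unit) favour. The aldehyde is α-branched and enolisable, but the medium is neutral, so C7 should keep its configuration.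

Step 21
Reactants: 33 ten-membered C6 allylic alcohol
Product: 36 trans-fused 6,12-lactone (α-methylene-γ-lactone; TBS ether at C8; acetate at C9; methyl ester on C10), via bis-trimethylsilyl derivative 34 (not isolated), via hydroxy acid 35 (not isolated)
Conditions: TMSOTf, 2,6-lutidine, CH2Cl2, 0 °C; then 0.5 M aq. citric acid, THF, rt; then PPTS (cat.), CH2Cl2, rt
Reagents that add atoms: none
Why: The silyl triflate converts the tert-butyl ester into the silyl ester (loss of isobutene) and caps C6–OH without ionising the allylic position, and mild acid then frees the γ-hydroxy acid, which closes to the γ-lactone by acyl substitution (5-exo-trig) with retention at C6.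

Step 22
Reactants: 36 lactone with C8 TBS ether
Product: 37 C8 alcohol of the lactone
Conditions: HF·pyridine, THF, 0 °C → rt
Reagents that add atoms: none
Why: Fluoride desilylation under acidic, non-basic conditions, chosen to avoid acetyl migration from O9 to O8 and conjugate addition to the methylene lactone.

Step 23
Reactants: 37 C8 alcohol; 25 (2S,3S)-3-chloro-2-hydroxy-2-methylbutanoic acid
Product: 39 C8 (2S,3S)-3-chloro-2-hydroxy-2-methylbutanoate of the lactone (C4=C5 still an alkene), via mixed trichlorobenzoic anhydride 38 (not isolated)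
Conditions: 25, 2,4,6-trichlorobenzoyl chloride, Et3N, THF, 0 °C; then 37, DMAP, toluene, rt → 40 °C
Reagents that add atoms: none
Why: Yamaguchi esterification through the mixed anhydride and DMAP; the tertiary hydroxyl of the acid is too hindered to compete and the acid has no α-hydrogen, so its two stereocentres are safe.

Step 24
Reactants: 39 C8 ester with C4=C5 alkene
Product: 40 target CNP0185503.2
Conditions: mCPBA, CH2Cl2, 0 °C; aq. NaHCO3 wash
Reagents that add atoms: 3-chloroperbenzoic acid OOC(=O)c1cccc(Cl)c1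
Why: Prilezhaev epoxidation, in which the peracid attacks only the electron-rich C4=C5 alkene and approach from the outer face of the folded ten-membered ring (substrate control, as in related germacranolide epoxidations) should give the (4R,5R) oxirane; the enoate and the methylene lactone are too electron-poor to react.

**Compound list**

1 | pent-4-yn-1-ol | C#CCCCO | starting material
2 | alkenylalane from carboalumination (O-aluminated) | C[Al](C)OCCC/C(C)=C/[Al](C)C | intermediate
3 | (E)-5-iodo-4-methylpent-4-en-1-ol | OCCC/C(C)=C/I | intermediate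
4 | (E)-5-iodo-4-methylpent-4-enal | O=CCC/C(C)=C/I | intermediate
5 | methyl (2E,6E)-7-iodo-6-methylhepta-2,6-dienoate | COC(=O)/C=C/CC/C(C)=C/I | intermediate
6 | 4-tert-butoxy-4-oxobutanoic acid (mono-tert-butyl succinate) | CC(C)(C)OC(=O)CCC(=O)O | starting material
7 | (R)-4-benzyloxazolidin-2-one | O=C1N[C@H](Cc2ccccc2)CO1 | starting material
8 | mixed pivalic anhydride of 6 | CC(C)(C)OC(=O)CCC(=O)OC(=O)C(C)(C)C | intermediate
9 | tert-butyl 4-[(R)-4-benzyl-2-oxooxazolidin-3-yl]-4-oxobutanoate | CC(C)(C)OC(=O)CCC(=O)N1[C@H](Cc2ccccc2)COC1=O | intermediate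
10 | 2-[(4-methoxybenzyl)oxy]acetaldehyde | O=CCOCc1ccc(OC)cc1 | starting material
11 | Z dibutylboron enolate of 9 | CCCCB(CCCC)O/C(=C\CC(=O)OC(C)(C)C)N1[C@H](Cc2ccccc2)COC1=O | intermediate
12 | tert-butyl (3R,4R)-3-[(R)-4-benzyl-2-oxooxazolidine-3-carbonyl]-4-hydroxy-5-[(4-methoxybenzyl)oxy]pentanoate | CC(C)(C)OC(=O)C[C@H]([C@@H](O)COCc1ccc(OC)cc1)C(=O)N1[C@H](Cc2ccccc2)COC1=O | intermediate
13 | TBS ether of 12 | CC(C)(C)OC(=O)C[C@H]([C@@H](O[Si](C)(C)C(C)(C)C)COCc1ccc(OC)cc1)C(=O)N1[C@H](Cc2ccccc2)COC1=O | intermediate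
14 | tert-butyl (3S,4R)-4-[(tert-butyldimethylsilyl)oxy]-3-(hydroxymethyl)-5-[(4-methoxybenzyl)oxy]pentanoate | CC(C)(C)OC(=O)C[C@@H](CO)[C@@H](O[Si](C)(C)C(C)(C)C)COCc1ccc(OC)cc1 | intermediate
15 | tert-butyl (3S,4R)-4-[(tert-butyldimethylsilyl)oxy]-5-[(4-methoxybenzyl)oxy]-3-{[(triethylsilyl)oxy]methyl}pentanoate | CC(C)(C)OC(=O)C[C@@H](CO[Si](CC)(CC)CC)[C@@H](O[Si](C)(C)C(C)(C)C)COCc1ccc(OC)cc1 | intermediate
16 | Mannich base, 2-[(dimethylamino)methyl] derivative of 15 (C2 epimers) | CC(C)(C)OC(=O)C(CN(C)C)[C@@H](CO[Si](CC)(CC)CC)[C@@H](O[Si](C)(C)C(C)(C)C)COCc1ccc(OC)cc1 | intermediate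
17 | trimethylammonium iodide of 16 | CC(C)(C)OC(=O)C(C[N+](C)(C)C)[C@@H](CO[Si](CC)(CC)CC)[C@@H](O[Si](C)(C)C(C)(C)C)COCc1ccc(OC)cc1.[I-] | intermediate
18 | tert-butyl (3S,4R)-4-[(tert-butyldimethylsilyl)oxy]-5-[(4-methoxybenzyl)oxy]-2-methylidene-3-{[(triethylsilyl)oxy]methyl}pentanoate | C=C(C(=O)OC(C)(C)C)[C@@H](CO[Si](CC)(CC)CC)[C@@H](O[Si](C)(C)C(C)(C)C)COCc1ccc(OC)cc1 | intermediate
19 | tert-butyl (3S,4R)-4-[(tert-butyldimethylsilyl)oxy]-5-hydroxy-2-methylidene-3-{[(triethylsilyl)oxy]methyl}pentanoate | C=C(C(=O)OC(C)(C)C)[C@@H](CO[Si](CC)(CC)CC)[C@@H](O[Si](C)(C)C(C)(C)C)CO | intermediate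
20 | tert-butyl (3S,4R)-4-[(tert-butyldimethylsilyl)oxy]-2-methylidene-5-oxo-3-{[(triethylsilyl)oxy]methyl}pentanoate | C=C(C(=O)OC(C)(C)C)[C@@H](CO[Si](CC)(CC)CC)[C@@H](O[Si](C)(C)C(C)(C)C)C=O | intermediate
21 | angelic acid, (Z)-2-methylbut-2-enoic acid | C/C=C(/C)C(=O)O | starting material
22 | (Z)-2-methylbut-2-en-1-ol | C/C=C(/C)CO | intermediate
23 | [(2S,3R)-2,3-dimethyloxiran-2-yl]methanol | C[C@H]1O[C@@]1(C)CO | intermediate
24 | (2R,3R)-2,3-dimethyloxirane-2-carboxylic acid | C[C@H]1O[C@@]1(C)C(=O)O | intermediate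
25 | (2S,3S)-3-chloro-2-hydroxy-2-methylbutanoic acid | OC(=O)[C@](C)(O)[C@H](C)Cl | intermediate
26 | lithium enolate of methyl 3-(dibenzylamino)-7-iodo-6-methylhept-6-enoate | [Li]O/C(OC)=C\C(CC/C(C)=C/I)N(Cc1ccccc1)Cc1ccccc1 | intermediate
27 | β-dibenzylamino aldol adduct (9S,8R,7S; C1/C10 anti pair) | COC(=O)C(C(CC/C(C)=C/I)N(Cc1ccccc1)Cc1ccccc1)[C@H](O)[C@H](O[Si](C)(C)C(C)(C)C)[C@H](CO[Si](CC)(CC)CC)C(=C)C(=O)OC(C)(C)C | intermediate
28 | amine N-oxide of 27 | COC(=O)C(C(CC/C(C)=C/I)[N+]([O-])(Cc1ccccc1)Cc1ccccc1)[C@H](O)[C@H](O[Si](C)(C)C(C)(C)C)[C@H](CO[Si](CC)(CC)CC)C(=C)C(=O)OC(C)(C)C | intermediate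
29 | tert-butyl (3S,4R,5S,6E,10E)-4-[(tert-butyldimethylsilyl)oxy]-5-hydroxy-11-iodo-6-(methoxycarbonyl)-10-methyl-2-methylidene-3-{[(triethylsilyl)oxy]methyl}undeca-6,10-dienoate | I/C=C(\C)CC/C=C(C(=O)OC)\[C@H](O)[C@H](O[Si](C)(C)C(C)(C)C)[C@H](CO[Si](CC)(CC)CC)C(=C)C(=O)OC(C)(C)C | intermediate
30 | 5-acetate of 29 | I/C=C(\C)CC/C=C(C(=O)OC)\[C@H](OC(C)=O)[C@H](O[Si](C)(C)C(C)(C)C)[C@H](CO[Si](CC)(CC)CC)C(=C)C(=O)OC(C)(C)C | intermediate
31 | primary C6 alcohol (triethylsilyl ether of 30 removed) | I/C=C(\C)CC/C=C(C(=O)OC)\[C@H](OC(C)=O)[C@H](O[Si](C)(C)C(C)(C)C)[C@H](CO)C(=C)C(=O)OC(C)(C)C | intermediate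
32 | seco iodoalkene aldehyde, tert-butyl (3R,4R,5S,6E,10E)-5-acetoxy-4-[(tert-butyldimethylsilyl)oxy]-3-formyl-11-iodo-6-(methoxycarbonyl)-10-methyl-2-methylideneundeca-6,10-dienoate | I/C=C(\C)CC/C=C(C(=O)OC)\[C@H](OC(C)=O)[C@H](O[Si](C)(C)C(C)(C)C)[C@H](C=O)C(=C)C(=O)OC(C)(C)C | intermediate
33 | ten-membered C6 allylic alcohol (H6 anti to H7) | C1/C(C)=C/[C@@H](O)[C@H](C(=C)C(=O)OC(C)(C)C)[C@@H](O[Si](C)(C)C(C)(C)C)[C@@H](OC(C)=O)/C(C(=O)OC)=C\C1 | intermediate
34 | C6 trimethylsilyl ether, C12 trimethylsilyl ester of the macrocycle | C1/C(C)=C/[C@@H](O[Si](C)(C)C)[C@H](C(=C)C(=O)O[Si](C)(C)C)[C@@H](O[Si](C)(C)C(C)(C)C)[C@@H](OC(C)=O)/C(C(=O)OC)=C\C1 | intermediate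
35 | macrocyclic γ-hydroxy acid | C1/C(C)=C/[C@@H](O)[C@H](C(=C)C(=O)O)[C@@H](O[Si](C)(C)C(C)(C)C)[C@@H](OC(C)=O)/C(C(=O)OC)=C\C1 | intermediate
36 | trans-fused 6,12-lactone with C8 TBS ether | C1/C(C)=C/[C@H]2OC(=O)C(=C)[C@@H]2[C@@H](O[Si](C)(C)C(C)(C)C)[C@@H](OC(C)=O)/C(C(=O)OC)=C\C1 | intermediate
37 | C8 alcohol of the lactone | C1/C(C)=C/[C@H]2OC(=O)C(=C)[C@@H]2[C@@H](O)[C@@H](OC(C)=O)/C(C(=O)OC)=C\C1 | intermediate
38 | mixed 2,4,6-trichlorobenzoic anhydride of 25 | O=C(OC(=O)[C@](C)(O)[C@H](C)Cl)c1c(Cl)cc(Cl)cc1Cl | intermediate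
39 | C8 (2S,3S)-3-chloro-2-hydroxy-2-methylbutanoate of the lactone (4,5-alkene) | C1/C(C)=C/[C@H]2OC(=O)C(=C)[C@@H]2[C@@H](OC(=O)[C@](C)(O)[C@H](C)Cl)[C@@H](OC(C)=O)/C(C(=O)OC)=C\C1 | intermediate
40 | CNP0185503.2 | C=C1C(=O)O[C@H]2[C@H]1[C@@H](OC(=O)[C@](C)(O)[C@H](C)Cl)[C@@H](OC(C)=O)/C(C(=O)OC)=C\CC[C@@]1(C)O[C@H]21 | target

**Step count**

Total: 24 steps. Longest linear sequence: 18 steps (steps 3–10, then 15–24).

**Steps most likely to fail**

Step 20. The alkenylchromium may add to the other face of the C6 aldehyde, because strain in the ten-membered transition state can override the Felkin–Anh preference. The fallback no longer relies on the C–C bond formation to set C6 but corrects it in the lactonisation. It sets out from 32, which under the same cyclisation conditions would then give the C6-epimeric macrocyclic alcohol F1. Treatment with TMSOTf/2,6-lutidine and then pH 7 buffer (no acid, so that the cis lactone does not close) would give the C6-epimeric hydroxy acid F2. Mitsunobu lactonisation (PPh3, DIAD, toluene, 0 °C) displaces the activated C6 oxygen by the carboxylate with inversion and returns to the route at lactone 36. A mixture of C6 epimers could be divided and sent down both paths to the same lactone.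

Step 15. The lithium amide may deprotonate the enoate at C2 or attack the ester carbonyl, the hindered aldehyde may react slowly, or the C1/C10 anti relation may be lost so that the Cope elimination gives a mixture of enoate geometries. The fallback brings C10 in as a preformed saturated ester enolate and introduces the C1=C10 double bond afterwards. It sets out from 5. Conjugate reduction with [(Ph3P)CuH]6 would give methyl (E)-7-iodo-6-methylhept-6-enoate F3. LiN(iPr)2 and PhSeBr would give the α-phenylselanyl ester F4. Its lithium enolate would add to aldehyde 20 (again Felkin–Anh) to give the α-selanyl aldol adduct F5. Oxidation with H2O2/pyridine at 0 °C and selenoxide syn-elimination into the C1 methylene, away from the carbinol carbon, would return to the route at 29.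

Step 23. Acylation of the hindered C8 hydroxyl may be slow. That would leave time for the unprotected tertiary hydroxyl of the acid to self-acylate, or for the acetyl group to shift from O9 to O8. The fallback couples a smaller acid that has no free hydroxyl and forms the chlorohydrin afterwards. It sets out from 37 and the epoxy acid 24. Yamaguchi esterification would give the C8 (2R,3R)-2,3-dimethyloxirane-2-carboxylate F6. HCl in Et2O/CH2Cl2 at −20 °C, before any C4–C5 oxirane is present, would open the glycidic ester at C3′ with inversion and return to the route at 39.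

**Further compounds**

F1 | step 20 | C6 epimer of macrocyclic alcohol 33 | C1/C(C)=C/[C@H](O)[C@H](C(=C)C(=O)OC(C)(C)C)[C@@H](O[Si](C)(C)C(C)(C)C)[C@@H](OC(C)=O)/C(C(=O)OC)=C\C1
F2 | step 20 | C6-epimeric macrocyclic γ-hydroxy acid | C1/C(C)=C/[C@H](O)[C@H](C(=C)C(=O)O)[C@@H](O[Si](C)(C)C(C)(C)C)[C@@H](OC(C)=O)/C(C(=O)OC)=C\C1
F3 | step 15 | methyl (E)-7-iodo-6-methylhept-6-enoate | COC(=O)CCCC/C(C)=C/I
F4 | step 15 | methyl (E)-7-iodo-6-methyl-2-(phenylselanyl)hept-6-enoate | COC(=O)C([Se]c1ccccc1)CCC/C(C)=C/I
F5 | step 15 | α-phenylselanyl aldol adduct of F4 and 20 | COC(=O)C([Se]c1ccccc1)(CCC/C(C)=C/I)[C@H](O)[C@H](O[Si](C)(C)C(C)(C)C)[C@H](CO[Si](CC)(CC)CC)C(=C)C(=O)OC(C)(C)C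
F6 | step 23 | C8 (2R,3R)-2,3-dimethyloxirane-2-carboxylate of lactone 37 | C1/C(C)=C/[C@H]2OC(=O)C(=C)[C@@H]2[C@@H](OC(=O)[C@]3(C)O[C@@H]3C)[C@@H](OC(C)=O)/C(C(=O)OC)=C\C1
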